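**Assumption:** the (R)-configured bisphosphine is taken to deliver the allyl group to the Re face of aldehyde 7, the face that gives the (R)-carbinol because CH2Ar outranks allyl. If the first run (chiral HPLC or MTPA esters of 8) shows the opposite sense, the (S)-ligand is used and nothing else changes.

**Structure check:** the carbinol carbon of 5 becomes C2′. Two carbons of 6 (C3′, C4′) and nine carbons of 10 (C5′ to C13′) complete the chain, and the terminal CH2 of each partner leaves as ethene in step 6. CH2Ar outranks the allyl, alkenyl and alkyl arms, so 8, 9, 11, 12, 13 and 14 are all (R). No structure needed correction.

**Design remarks:** the acetate is installed before the metathesis. Alcohol 5 is made by hydroboration of styrene 3, so aldehyde 7 arises only inside the key step. Compound 2 is also listed by fine-chemical suppliers, and buying it would save one step; the count below starts from 1.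

## Structural features

The target 14 has a single ring, a 1,4-benzoquinone (C1–C6, carbonyls at C3 and C6), which carries a methoxy group at C5 and, at C1, a saturated thirteen-carbon chain joined through its C1′ methylene, so the C6 carbonyl is flanked by both substituents and the C3 carbonyl by two ring CH groups. The chain holds the only stereocentre, C2′, an (R)-configured secondary acetate that is homobenzylic to the ring and continues as an unbranched undecyl group. No second stereocentre stands next to it, so the configuration must come from a chiral catalyst or reagent. The two carbon arms at C2′ (C1′H2–ring and C3′H2–alkyl) are sterically almost alike, so reduction of the corresponding ketone would discriminate poorly, whereas C–C bond formation at an aldehyde carbon only has to tell H from a carbon arm. The quinone is an oxidant and a Michael acceptor and must appear last; the acetate is base-labile and, because C1′ in 14 is vinylogously acidic toward the C3 carbonyl, can be lost by β-elimination. The real difficulty is twofold: the aldehyde that corresponds to C2′ is an arylacetaldehyde with doubly activated α-protons that self-condenses readily, and the two quinone oxygens must sit para to each other with the chain and the methoxy group both ortho to the same carbonyl. The key step exploits the C1′–C2′ two-carbon arm: as a 2-arylethanol it is dehydrogenated in situ, so the C2′–C3′ bond and the stereocentre are made while the aldehyde exists only fleetingly. The ring problem is handled by buying the carbon–oxygen–methoxy 1,2,3 pattern in 1, whose position para to the hydroxyl is free and becomes C3.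

## Logic of the disconnections

**14 to 13.** The C3=O bond is removed and the C6 carbonyl is returned to a phenolic C–OH. The quinone is too electrophilic and too easily reduced to carry through C–C bond formation or hydrogenation. In 13 both positions ortho to the hydroxyl are occupied, so only the para carbon can take the new oxygen. The forward step needs an oxidant that works near neutrality and spares the acetate.

**13 to 11 (through 12).** The phenolic hydrogen is exchanged for a benzyl group and a C4′=C5′ double bond is introduced. In the forward direction one hydrogenation cuts the O–CH2Ph bond and saturates the π bond, so the protecting group costs no removal step. The gain is an alkene that invites a metathesis cut. The demand is that hydrogen must not cleave the C2′–O bond or reduce the arene.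

**11 to 9 and 10.** The C4′=C5′ double bond is cut. This removes the lipophilic tail as 10, a commodity chemical, and leaves a five-carbon homoallylic unit, which is exactly what an allylation produces. The forward step must favour the cross product over the homodimers; alkene geometry is irrelevant.

**9 to 8.** The acetyl C–O bond is cut. The free alcohol is the native product of the allylation, and an acetate would not survive carbonate at 100 °C. The forward acylation must leave the C2′–O bond intact so that the configuration is kept.

**8 to 5 and 6 (through 7).** The C2′–C3′ bond between the carbinol carbon and the allyl CH2 is cut. Of the bonds at the stereocentre, this is the one whose formation happens at an sp2 carbon bearing H and one carbon arm, and it can be made from the alcohol so that 7 never accumulates. The stereocentre disappears and the precursors are achiral 5 and bulk 6. The forward step needs catalyst-controlled Re-face addition, suppression of aldol chemistry of 7, and tolerance of the benzyl ether.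

**5 to 3 (through 4).** The C2′–O bond of the primary alcohol is cut and a C1′=C2′ double bond takes its place; forward, this is an anti-Markovnikov hydration. It reaches the alcohol oxidation level directly. A cut that made 5 by oxidative cleavage of a longer alkene and reduction would pass through 7 before the key step, which this one avoids. The gain is 3, which has no sp3 functional group. The demand is that boron goes to the terminal carbon only and that the benzyl ether survives alkaline peroxide.

**3 to 2.** The C1′=C2′ double bond is cut and C2′ is removed as a methylene unit. The carbonyl compound 2 is non-enolisable and robust, and it carries all three ring substituents in their final positions. The forward olefination must reach a carbonyl flanked by an ortho benzyloxy group, and no base-sensitive group is present to interfere.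

**2 to 1.** The O–CH2Ph bond is cut. The phenol must be masked against the ylide base, alkaline peroxide, carbonate at 100 °C and the ruthenium carbene; 1 is purchased.

## Other disconnections considered

**Alternative 1:** The cut goes through the arene. The benzene ring of A1, (R)-1-(3-hydroxy-5-methoxyphenyl)tridecan-2-yl acetate, is opened into the chiral cyclobutenone A2, (R)-1-(3-oxocyclobut-1-en-1-yl)tridecan-2-yl acetate, and methoxyacetylene A3. Forward, heating A2 with A3 would start a pericyclic cascade: 4π opening to a vinylketene, [2+2] addition to A3, a second 4π opening, then 6π closure and tautomerisation. This puts OH, OMe and the chain in a 1,3,5 relationship, and para-oxidation of A1 at the carbon between OMe and chain would give 14.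
- In favour: the oxygen pattern is created regiospecifically in one metal-free step, no phenol protection and no hydrogenation are needed, and the acetate is in place throughout. On these points it is better than the chosen plan.
- Against: the key step does not touch the stereocentre, so A2 needs its own asymmetric synthesis of a homopropargylic carbinol followed by ketene cycloaddition and dehalogenation. A2 carries an acetoxy group β to a vinylogously acidic methylene and would be heated, which invites elimination. A3 is volatile and has to be prepared. The final oxidation of A1 must take place at a carbon flanked by two substituents, with ortho attack as a competitor, whereas the para carbon of 13 is unhindered.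
- Comparison: on structure, the ring is built here and bought in the chosen plan. On mechanism, a thermal cascade replaces catalyst control and gives no help with configuration. On step count the two are about equal.

**Alternative 2:** The carbinol oxygen is tied back to the ring. The C2′ oxygen and quinone carbon C6 become O1 and C7a of A4, (R)-5,7-dimethoxy-2-undecyl-2,3-dihydrobenzofuran, which is traced to the flat benzofuran A5, 5,7-dimethoxy-2-undecylbenzofuran. Forward, asymmetric hydrogenation of the C2=C3 bond of A5 would set the stereocentre. Oxidative dealkylation across the para O1/5-OMe pair with (NH4)2Ce(NO3)6 (tetravalent cerium) would open the ring to the hydroxy quinone A6, (R)-2-(2-hydroxytridecyl)-6-methoxy-1,4-benzoquinone, and acetylation would finish.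
- In favour: A5 is achiral and easily assembled by annulation of an ortho-halophenol with a terminal alkyne. The tether masks phenol and carbinol at once. The stereo-defining step adds only hydrogen, so it is better in atom economy, and the route is equal or shorter in step count.
- Against: 2-alkylbenzofurans need specialised catalysts under pressure, such as the one formed from Ru(cod)(2-methylallyl)2 and a chiral N-heterocyclic carbene. Facial discrimination depends on a long flexible alkyl group, and the 7-methoxy group next to O1 may disturb binding. The oxidative opening must break the aryl–oxygen bond of a secondary alkyl ether rather than a methyl ether. The acetylation would then be run on a free quinone, which the chosen plan avoids by acylating three steps before the quinone exists.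
- Comparison: on structure, the tether is elegant but moves two uncertain steps behind the stereocentre. On mechanism, hydrogenation and allylation are both catalyst-controlled, but the allylation is the more general for this substrate class.

**Alternative 3:** The cut is the C–O bond of the ring oxygen that lies meta to both OMe and chain. Phenol A1 is traced to the boronate A7, (R)-1-[3-methoxy-5-(4,4,5,5-tetramethyl-1,3,2-dioxaborolan-2-yl)phenyl]tridecan-2-yl acetate, and that to the 1,3-disubstituted arene A8, (R)-1-(3-methoxyphenyl)tridecan-2-yl acetate. Forward, sterically governed C–H borylation of A8 with a pinacol-derived diboron reagent, catalysed by [Ir(OMe)(cod)]2 with 4,4′-di-tert-butyl-2,2′-bipyridine, would functionalise the one C–H that has no ortho substituent. Oxidation of the C–B bond would give A1, and para-oxidation would give 14.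
- In favour: the regiochemistry of borylation in 1,3-disubstituted benzenes is highly predictable, and the acetate and stereocentre are spectators. The aryl part comes from the purchasable alcohol A9, 2-(3-methoxyphenyl)ethanol, so no protecting group and no construction of the two-carbon arm are needed. The front end is therefore better than that of the chosen plan.
- Against: the key step makes neither the chain nor the stereocentre, which would still require the allylation and metathesis of the chosen plan starting from A9. One oxygen costs two steps (borylation, C–B oxidation), and the basic peroxide usually used for the second threatens the acetate. The final oxidation has the same hindered-para problem as in Alternative 1.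
- Comparison: on step count it is one step shorter on paper, since three front-end steps are saved and two are spent on the extra oxygen; on this point it is the better. On structure, the chosen plan buys all three ring substituents in place, while this one buys two and makes the third.

Key step: step 4

## Route

Step 1
Reactants: 1 2-hydroxy-3-methoxybenzaldehyde (o-vanillin)
Product: 2 2-(benzyloxy)-3-methoxybenzaldehyde
Conditions: BnBr, K2CO3, DMF, rt → 50 °C
Reagents that add atoms: benzyl bromide, BrCc1ccccc1
Why: Williamson ether synthesis, in which the phenoxide formed by K2CO3 displaces bromide by SN2; the non-enolisable aldehyde is a spectator, and benzyl is chosen because it withstands steps 2 to 6 and is removed without an extra operation in step 7.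

Step 2
Reactants: 2 2-(benzyloxy)-3-methoxybenzaldehyde
Product: 3 2-(benzyloxy)-1-ethenyl-3-methoxybenzene
Conditions: Ph3PCH3Br, KOtBu, THF, 0 °C → rt
Reagents that add atoms: methyltriphenylphosphonium bromide, C[P+](c1ccccc1)(c1ccccc1)c1ccccc1.[Br-]
Why: Wittig methylenation, in which the unstabilised ylide adds to the aryl aldehyde and the oxaphosphetane collapses to the styrene and Ph3PO; the aldehyde has no α-hydrogen, so the strong base finds nothing to enolise, and the ethers are inert.

Step 3
Reactants: 3 2-(benzyloxy)-1-ethenyl-3-methoxybenzene
Product: 5 2-[2-(benzyloxy)-3-methoxyphenyl]ethanol, via trialkylborane 4 (not isolated)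
Conditions: 9-BBN (1.2 equiv), THF, 0 °C → rt; then aq. NaOH, 30 % H2O2, 0 °C → rt
Reagents that add atoms: 9-borabicyclo[3.3.1]nonane (9-BBN; its atoms are retained in 4 only), B1C2CCCC1CCC2; hydrogen peroxide, OO
Why: Hydroboration–oxidation (Brown), in which the bulky dialkylborane adds boron to the terminal carbon of the styrene through a four-centre transition state to give 4, and alkaline peroxide replaces the C–B bond by C–OH through 1,2-migration. The primary alcohol is reached without any carbonyl intermediate, and the benzyl and methyl ethers are stable to both stages.

Step 4
Reactants: 5 2-[2-(benzyloxy)-3-methoxyphenyl]ethanol; 6 allyl acetate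
Product: 8 (R)-1-[2-(benzyloxy)-3-methoxyphenyl]pent-4-en-2-ol, via arylacetaldehyde 7 (not isolated)
Conditions: [Ir(cod)Cl]2 (2.5 mol %), (R)-BINAP (5 mol %), 4-Cl-3-NO2-C6H3CO2H (10 mol %), Cs2CO3 (20 mol %), 6 (excess), THF, 100 °C, sealed tube
Reagents that add atoms: allyl acetate (compound 6), C=CCOC(C)=O
Why: This is the iridium-catalysed transfer-hydrogenative carbonyl allylation at the alcohol oxidation level, a known coupling of primary alcohols with allyl acetate, applied here to a 2-arylethanol. [Ir(cod)Cl]2, the bisphosphine, the nitrobenzoic acid, Cs2CO3 and 6 assemble an ortho-cyclometallated π-allyl C,O-benzoate complex of trivalent iridium; the iridium alkoxide of 5 undergoes β-hydride elimination to release aldehyde 7 and an iridium hydride, and deprotonation of that hydride gives monovalent iridium, which ionises 6 and regenerates the π-allyl complex. The σ-allyl form adds to iridium-bound 7 through a closed six-membered chair transition state, forming the C2–C3 bond of 8, and the homoallyl alkoxide is released by exchange with fresh 5. No ring is closed. The one new stereocentre is controlled by the chiral bisphosphine, which together with the C,O-benzoate makes iridium a defined stereogenic centre and leaves only the Re face of 7 open to the allyl terminus, giving (R). The selectivity needed is enantiofacial, and it depends on the large difference between H and the CH2Ar arm at the carbonyl carbon rather than on any substrate bias. Chemoselectivity over aldol condensation comes from the low stationary concentration of 7, which forms only as fast as it is consumed, and 8 is not re-oxidised because its alkene occupies the coordination site needed for β-hydride elimination. The benzyl ether, the methyl ether and the arene take no part in the cycle.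

Step 5
Reactants: 8 (R)-1-[2-(benzyloxy)-3-methoxyphenyl]pent-4-en-2-ol
Product: 9 (R)-1-[2-(benzyloxy)-3-methoxyphenyl]pent-4-en-2-yl acetate
Conditions: Ac2O, pyridine, DMAP (cat.), CH2Cl2, 0 °C → rt
Reagents that add atoms: acetic anhydride, CC(=O)OC(C)=O
Why: DMAP-catalysed (Steglich-type) acylation on oxygen; no bond to C2 is broken, so the (R) configuration is retained, and the target's ester also masks the hydroxyl during metathesis.

Step 6
Reactants: 9 (R)-1-[2-(benzyloxy)-3-methoxyphenyl]pent-4-en-2-yl acetate; 10 1-decene
Product: 11 (R,E)-1-[2-(benzyloxy)-3-methoxyphenyl]tridec-4-en-2-yl acetate
Conditions: 10 (4 equiv), second-generation Grubbs catalyst (H2IMes)(PCy3)Cl2Ru=CHPh (3–5 mol %), CH2Cl2, 40 °C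
Reagents that add atoms: 1-decene (compound 10), C=CCCCCCCCC
Why: Olefin cross-metathesis (Chauvin mechanism, [2+2] cycloaddition and cycloreversion at the ruthenium alkylidene) between two unhindered terminal alkenes; the excess of inexpensive 10 and loss of ethene drive the hetero-coupling, and the non-polar homodimer of 10 separates easily. An E/Z mixture with E predominant is expected and does not matter because step 7 saturates the double bond; acetate, benzyl ether and stereocentre are untouched.

Step 7
Reactants: 11 (R,E)-1-[2-(benzyloxy)-3-methoxyphenyl]tridec-4-en-2-yl acetate
Product: 13 (R)-1-(2-hydroxy-3-methoxyphenyl)tridecan-2-yl acetate, via saturated benzyl ether 12 (not isolated)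
Conditions: H2 (1 atm), Pd/C (10 wt %), EtOAc, rt
Reagents that add atoms: none
Why: Heterogeneous catalytic hydrogenation saturates the disubstituted alkene to give 12, and hydrogenolysis of the benzylic C–O bond then frees the phenol. The acetate sits on a homobenzylic, non-allylic carbon and is not a hydrogenolysis substrate, EtOAc excludes transesterification, and the stereocentre has no reactive bond and stays (R).

Step 8
Reactants: 13 (R)-1-(2-hydroxy-3-methoxyphenyl)tridecan-2-yl acetate
Product: 14 (R)-1-(5-methoxy-3,6-dioxocyclohexa-1,4-dien-1-yl)tridecan-2-yl acetate
Conditions: (KSO3)2NO (2.5 equiv), aq. KH2PO4, acetone/H2O, 0 °C → rt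
Reagents that add atoms: potassium nitrosodisulfonate, [O]N(S(=O)(=O)[O-])S(=O)(=O)[O-].[K+].[K+]
Why: Teuber oxidation, in which (KSO3)2NO abstracts the phenolic hydrogen, a second equivalent couples at the only unsubstituted para carbon, and loss of imidodisulfonate gives the para-quinone; both ortho positions are blocked by the chain and OMe. The buffered, near-neutral medium spares the acetate and the stereocentre.

## Compound list

1 | 2-hydroxy-3-methoxybenzaldehyde (o-vanillin) | COc1cccc(C=O)c1O | starting material
2 | 2-(benzyloxy)-3-methoxybenzaldehyde | COc1cccc(C=O)c1OCc1ccccc1 | intermediate
3 | 2-(benzyloxy)-1-ethenyl-3-methoxybenzene | C=Cc1cccc(OC)c1OCc1ccccc1 | intermediate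
4 | 9-{2-[2-(benzyloxy)-3-methoxyphenyl]ethyl}-9-borabicyclo[3.3.1]nonane (not isolated) | B1(C2CCCC1CCC2)CCc1cccc(OC)c1OCc1ccccc1 | intermediate
5 | 2-[2-(benzyloxy)-3-methoxyphenyl]ethanol | OCCc1cccc(OC)c1OCc1ccccc1 | intermediate
6 | allyl acetate | C=CCOC(C)=O | starting material
7 | [2-(benzyloxy)-3-methoxyphenyl]acetaldehyde (not isolated) | O=CCc1cccc(OC)c1OCc1ccccc1 | intermediate
8 | (R)-1-[2-(benzyloxy)-3-methoxyphenyl]pent-4-en-2-ol | C=CC[C@H](Cc1cccc(OC)c1OCc1ccccc1)O | intermediate
9 | (R)-1-[2-(benzyloxy)-3-methoxyphenyl]pent-4-en-2-yl acetate | C=CC[C@H](Cc1cccc(OC)c1OCc1ccccc1)OC(C)=O | intermediate
10 | 1-decene | C=CCCCCCCCC | starting material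
11 | (R,E)-1-[2-(benzyloxy)-3-methoxyphenyl]tridec-4-en-2-yl acetate (E drawn; E/Z mixture carried on) | CCCCCCCC/C=C/C[C@H](Cc1cccc(OC)c1OCc1ccccc1)OC(C)=O | intermediate
12 | (R)-1-[2-(benzyloxy)-3-methoxyphenyl]tridecan-2-yl acetate (not isolated) | CCCCCCCCCCC[C@H](Cc1cccc(OC)c1OCc1ccccc1)OC(C)=O | intermediate
13 | (R)-1-(2-hydroxy-3-methoxyphenyl)tridecan-2-yl acetate | CCCCCCCCCCC[C@H](Cc1cccc(OC)c1O)OC(C)=O | intermediate
14 | (R)-1-(5-methoxy-3,6-dioxocyclohexa-1,4-dien-1-yl)tridecan-2-yl acetate | CCCCCCCCCCC[C@H](CC1=CC(=O)C=C(OC)C1=O)OC(C)=O | target

## Step count and least certain steps

Total step count: 8. Longest linear sequence: 8 steps (1 to 14); 6 and 10 enter as purchased coupling partners.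

**Step 4 (key step).** The most likely failure is carbonate-mediated aldol self-condensation of the transient aldehyde outrunning the allylation, because its α-protons are both benzylic and α to the carbonyl and the reaction runs at 100 °C. The second concern is erosion of enantiofacial selectivity if the ortho-benzyloxy group disturbs the chair transition state. The fallback moves the carbonyl addition to −78 °C, removes the base and replaces catalyst control by a stoichiometric chiral allylborane. It sets out from 5. Oxidation with Dess–Martin periodinane (CH2Cl2, NaHCO3, 0 °C → rt) gives 7, which is passed through a short silica plug and used at once. Aldehyde 7 is added at −78 °C in Et2O to the enantiomer of B-allyldiisopinocampheylborane that derives from (−)-α-pinene, made from the corresponding Ipc2BOMe and CH2=CHCH2MgBr with the magnesium salts filtered off. After NaOH/H2O2 work-up this should give 8, where the route is rejoined. Addition goes through a chair Zimmerman–Traxler transition state, and the established facial preference of this reagent points to Re-face attack; the sense is checked as in the main route. No new compound arises on this path.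

**Step 6.** The risk is double-bond migration by ruthenium hydride species before metathesis, which would give chain homologues one carbon shorter or longer that cannot be separated after hydrogenation; self-metathesis of 9 would also cost material. The fallback fixes the chain length by the reagents. It sets out from 9. Hydroboration of the terminal alkene with 9-BBN (THF) gives (R)-5-(9-borabicyclo[3.3.1]nonan-9-yl)-1-[2-(benzyloxy)-3-methoxyphenyl]pentan-2-yl acetate F1, which is not isolated. Alkyl–alkyl Suzuki–Miyaura coupling with 1-bromooctane (Pd(OAc)2, PCy3, K3PO4·H2O, THF, rt; zerovalent palladium formed in situ) gives 12 directly, where the route is rejoined before step 7.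

**Step 7.** The risk is a stalled hydrogenolysis: the benzyl ether sits between two ortho substituents, and ruthenium or phosphine residues from step 6 can poison the palladium surface, so the reaction may stop after alkene saturation. The fallback separates the two events and uses no heterogeneous catalyst. It sets out from 11. Diimide reduction (2-nitrobenzenesulfonohydrazide, Et3N, CH2Cl2, rt) saturates the alkene and gives 12, which is isolated. Lewis-acid debenzylation with BCl3 and pentamethylbenzene as cation scavenger (CH2Cl2, −78 °C) then gives 13, where the route resumes; the methyl ether and the acetate are expected to survive at this temperature. No new compound arises on this path.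

**Step 8.** The risk is incomplete oxidation: the lipophilic phenol dissolves poorly in the aqueous phase where the radical salt is, and the salt decomposes on standing. A drift to higher pH could also cause β-elimination of the acetate from the product, whose C1′ protons are vinylogously acidic. The fallback replaces the stoichiometric aqueous radical oxidant by a homogeneous catalytic aerobic oxidation: the divalent cobalt complex Co(salen) (catalytic) under O2 (1 atm) in DMF or MeCN at rt, which operates through a cobalt–dioxygen adduct and delivers the oxygen to the same free para position. It sets out from 13 and returns at 14 with no new compound.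

## Further compounds

F0 | step 4 | none | none
F1 | step 6 | (R)-5-(9-borabicyclo[3.3.1]nonan-9-yl)-1-[2-(benzyloxy)-3-methoxyphenyl]pentan-2-yl acetate | B1(C2CCCC1CCC2)CCC[C@H](Cc1cccc(OC)c1OCc1ccccc1)OC(C)=O
F0 | step 7 | none | none
F0 | step 8 | none | none
A1 | alternative 1 | (R)-1-(3-hydroxy-5-methoxyphenyl)tridecan-2-yl acetate | CCCCCCCCCCC[C@H](Cc1cc(O)cc(OC)c1)OC(C)=O
A2 | alternative 1 | (R)-1-(3-oxocyclobut-1-en-1-yl)tridecan-2-yl acetate | CCCCCCCCCCC[C@H](CC1=CC(=O)C1)OC(C)=O
A3 | alternative 1 | methoxyacetylene | COC#C
A4 | alternative 2 | (R)-5,7-dimethoxy-2-undecyl-2,3-dihydrobenzofuran | CCCCCCCCCCC[C@@H]1Cc2cc(OC)cc(OC)c2O1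
A5 | alternative 2 | 5,7-dimethoxy-2-undecylbenzofuran | CCCCCCCCCCCc1cc2cc(OC)cc(OC)c2o1
A6 | alternative 2 | (R)-2-(2-hydroxytridecyl)-6-methoxy-1,4-benzoquinone | CCCCCCCCCCC[C@H](CC1=CC(=O)C=C(OC)C1=O)O
A7 | alternative 3 | (R)-1-[3-methoxy-5-(4,4,5,5-tetramethyl-1,3,2-dioxaborolan-2-yl)phenyl]tridecan-2-yl acetate | CCCCCCCCCCC[C@H](Cc1cc(OC)cc(c1)B1OC(C)(C)C(C)(C)O1)OC(C)=O
A8 | alternative 3 | (R)-1-(3-methoxyphenyl)tridecan-2-yl acetate | CCCCCCCCCCC[C@H](Cc1cccc(OC)c1)OC(C)=O
A9 | alternative 3 | 2-(3-methoxyphenyl)ethanol | OCCc1cccc(OC)c1
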